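**Plan**

- Ring A is the oxolane that carries the 4-hydroxy-3-methoxyphenyl group; ring B is the one that carries the prenyloxyaryl group. The retrosynthesis cuts, in this order: the aryl O–Si bond, the O–CH2 bond of ring B (back to a γ-lactone), the aryl–C bond at the benzylic carbon of ring A, the O–CH2 bond of ring A, the two cyclopropane C–C bonds, then the ester C–O and vinyl–carbinol C–C bonds.
- Enabling feature: the ring-fusion carbon next to the phenol-bearing CH carries two one-carbon branches, that CH and the ring B methylene. Drawn as a formyl group and a lactone carbonyl, they doubly activate a cyclopropane built from this carbon, the other ring-fusion CH and the ring A methylene. Strain-driven 1,3-shift of that methylene from carbon to the formyl oxygen closes ring A.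
- Forward order: allylic carbinol, then allylic formyl-diazo ester, then ring B as a lactone fused to the cyclopropane (the lactone serves as tether, second acceptor and masked CH2), then ring A by rearrangement. The phenol ring is then added to the enol ether, the lactone is reduced and re-closed as the ether, and the silyl group is removed.
- Stereochemistry: the prenyloxyaryl carbinol centre comes from a lipase resolution. The adjacent ring-fusion CH comes from substrate-controlled cyclopropanation (aryl exo). The other ring-fusion CH and the phenol-bearing centre come from convex-face syn aryl-rhodation and protonation.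

Key step: step 7

Remark: compound 13, (chloromethylene)dimethyliminium chloride and glyoxylic acid chloride p-toluenesulfonylhydrazone are taken as purchased reagents.

**Step 1**
Reactants: 1 vanillin
Product: 2 3-methoxy-4-[(3-methylbut-2-en-1-yl)oxy]benzaldehyde
Conditions: 1-bromo-3-methylbut-2-ene, K2CO3, DMF, rt
Reagents that add atoms: 1-bromo-3-methylbut-2-ene, CC(C)=CCBr
Why: Williamson ether synthesis; the phenoxide is the only nucleophile present under carbonate and is alkylated at oxygen by the allylic bromide.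

**Step 2**
Reactants: 2 3-methoxy-4-[(3-methylbut-2-en-1-yl)oxy]benzaldehyde
Product: 4 racemic 1-{3-methoxy-4-[(3-methylbut-2-en-1-yl)oxy]phenyl}prop-2-en-1-yl acetate, via bromomagnesium alkoxide 3 (not isolated)
Conditions: CH2=CHMgBr, THF, −78 to 0 °C; then Ac2O, 0 °C to rt
Reagents that add atoms: vinylmagnesium bromide, C=C[Mg]Br; acetic anhydride, CC(=O)OC(C)=O
Why: Grignard 1,2-addition to the aldehyde followed by O-acylation of the magnesium alkoxide in the same flask; the carbinol centre is made racemic on purpose and is resolved in step 3.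

**Step 3**
Reactants: 4 racemic 1-{3-methoxy-4-[(3-methylbut-2-en-1-yl)oxy]phenyl}prop-2-en-1-yl acetate
Product: 5 (1R)-1-{3-methoxy-4-[(3-methylbut-2-en-1-yl)oxy]phenyl}prop-2-en-1-ol
Conditions: immobilised Candida antarctica lipase B, n-BuOH, t-BuOMe, 30 °C, stopped near half conversion
Reagents that add atoms: none
Why: Lipase-catalysed kinetic resolution by enantioselective alcoholysis (aryl as the large and vinyl as the medium group) should cleave only the (R)-acetate, so the (R)-alcohol is released, the unreacted (S)-acetate is removed by chromatography, and the absolute configuration of the route is fixed here.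

**Step 4**
Reactants: 5 (1R)-1-{3-methoxy-4-[(3-methylbut-2-en-1-yl)oxy]phenyl}prop-2-en-1-ol
Product: 7 (1R)-1-{3-methoxy-4-[(3-methylbut-2-en-1-yl)oxy]phenyl}prop-2-en-1-yl diazoacetate, via tosylhydrazone ester 6 (not isolated)
Conditions: glyoxylic acid chloride p-toluenesulfonylhydrazone, PhNMe2, CH2Cl2, 0 °C; then Et3N, 0 °C to rt
Reagents that add atoms: glyoxylic acid chloride p-toluenesulfonylhydrazone, Cc1ccc(cc1)S(=O)(=O)NN=CC(Cl)=O
Why: O-acylation by the acid chloride and base-induced loss of sulfinate from the tosylhydrazone (Bamford–Stevens-type diazo formation) give the allylic diazoacetate without breaking the C–O bond of the stereocentre.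

**Step 5**
Reactants: 7 (1R)-1-{3-methoxy-4-[(3-methylbut-2-en-1-yl)oxy]phenyl}prop-2-en-1-yl diazoacetate
Product: 9 (1R)-1-{3-methoxy-4-[(3-methylbut-2-en-1-yl)oxy]phenyl}prop-2-en-1-yl 2-diazo-3-oxopropanoate, via iminium chloride 8 (not isolated)
Conditions: (chloromethylene)dimethyliminium chloride, 2,6-lutidine, CH2Cl2, 0 °C; then aq. NaOAc/AcOH buffer (pH 5), 0 °C
Reagents that add atoms: (chloromethylene)dimethyliminium chloride, C[N+](C)=CCl.[Cl-]; water, O
Why: Vilsmeier formylation at the nucleophilic diazo carbon, as known for simple alkyl diazoacetates, gives an iminium salt that hydrolyses to the formyl diazo ester, while the hindered base keeps HCl away from the allylic benzylic ester and the prenyl ether.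

**Step 6**
Reactants: 9 (1R)-1-{3-methoxy-4-[(3-methylbut-2-en-1-yl)oxy]phenyl}prop-2-en-1-yl 2-diazo-3-oxopropanoate
Product: 10 (1S,4R,5R)-4-{3-methoxy-4-[(3-methylbut-2-en-1-yl)oxy]phenyl}-2-oxo-3-oxabicyclo[3.1.0]hexane-1-carbaldehyde
Conditions: Rh2(OAc)4 (1 mol %), CH2Cl2, 40 °C, slow addition of 9
Reagents that add atoms: none
Why: Rhodium-carbenoid intramolecular cyclopropanation of an allylic α-diazo-β-oxo ester onto the tethered vinyl group; cis fusion of the two new centres is enforced by the five-membered lactone, and the alkene face should be set by the carbinol centre, whose aryl group takes the exo position anti to the new methylene bridge.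

**Step 7**
Reactants: 10 (1S,4R,5R)-4-{3-methoxy-4-[(3-methylbut-2-en-1-yl)oxy]phenyl}-2-oxo-3-oxabicyclo[3.1.0]hexane-1-carbaldehyde
Product: 12 (3R,3aS)-3-{3-methoxy-4-[(3-methylbut-2-en-1-yl)oxy]phenyl}-3a,4-dihydro-1H,3H-furo[3,4-c]furan-1-one (ring A as cyclic enol ether O–CH=C conjugated to the ring B lactone), via ammonium enolate 11 (not isolated)
Conditions: DABCO (0.3 equiv), DMSO, 100 °C
Reagents that add atoms: none
Why: DABCO should open the cyclopropane by SN2 attack at its CH2 carbon, breaking the bond to the quaternary carbon and releasing the ring strain to give the formyl-lactone enolate 11; the formyl enolate oxygen then displaces the ammonium group, which forms the O–CH2 bond of ring A and returns the catalyst. The closest known reaction type is the Cloke–Wilson rearrangement of cyclopropyl aldehydes and ketones in its amine-catalysed form for 1,1-dicarbonyl cyclopropanes. Ring A closes in the 5-exo-tet mode. No new stereocentre is formed: the ring-fusion CH is not touched and the quaternary carbon becomes sp2. The step needs attack at CH2 and not at the ring-fusion CH, which the lower substitution of CH2 secures, and O- and not C-alkylation of the enolate, which is secured because C-alkylation only returns 10 reversibly while O-alkylation gives the stable push-pull enol ether. Closure through the lactone carbonyl oxygen is excluded because it would give a bridged bicycle with a bridgehead double bond.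

**Step 8**
Reactants: 13 2-methoxy-4-(4,4,5,5-tetramethyl-1,3,2-dioxaborolan-2-yl)phenol
Product: 14 triisopropyl[2-methoxy-4-(4,4,5,5-tetramethyl-1,3,2-dioxaborolan-2-yl)phenoxy]silane
Conditions: i-Pr3SiCl, imidazole, DMF, rt
Reagents that add atoms: chlorotriisopropylsilane, CC(C)[Si](Cl)(C(C)C)C(C)C
Why: Imidazole-promoted O-silylation of the phenol; the bulky aryl silyl ether is chosen to survive the hydride reduction and the sulfonylation later in the route.

**Step 9**
Reactants: 12 (3R,3aS)-3-{3-methoxy-4-[(3-methylbut-2-en-1-yl)oxy]phenyl}-3a,4-dihydro-1H,3H-furo[3,4-c]furan-1-one; 14 triisopropyl[2-methoxy-4-(4,4,5,5-tetramethyl-1,3,2-dioxaborolan-2-yl)phenoxy]silane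
Product: 15 (3R,3aS,6R,6aR)-3-{3-methoxy-4-[(3-methylbut-2-en-1-yl)oxy]phenyl}-6-{3-methoxy-4-[(triisopropylsilyl)oxy]phenyl}tetrahydro-1H,3H-furo[3,4-c]furan-1-one
Conditions: [Rh(OH)(cod)]2 (3 mol %), dioxane/H2O 10:1, 50 °C
Reagents that add atoms: none
Why: Proposed new method: an aryl–rhodium species formed by transmetallation from 14 should add syn across the enol-ether double bond of 12 with the aryl group going to the oxygen-bearing β-carbon, from the convex face because only there can the new carbon–rhodium bond at the ring-fusion carbon develop towards a cis-fused bicycle, and hydrolysis of the rhodium enolate then places H on the same face, so the aryl group ends exo and the ring fusion cis under control of the existing ring-fusion centre, while β-oxygen elimination is disfavoured because the ring C–O bond lies near the enolate plane; the closest known reaction type is the Hayashi–Miyaura 1,4-addition of arylboron reagents to unsaturated lactones and to cyclic β-alkoxy enones such as chromones.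

**Step 10**
Reactants: 15 (3R,3aS,6R,6aR)-3-{3-methoxy-4-[(3-methylbut-2-en-1-yl)oxy]phenyl}-6-{3-methoxy-4-[(triisopropylsilyl)oxy]phenyl}tetrahydro-1H,3H-furo[3,4-c]furan-1-one
Product: 16 {(2R,3S,4S)-4-[(R)-hydroxy{3-methoxy-4-[(3-methylbut-2-en-1-yl)oxy]phenyl}methyl]-2-{3-methoxy-4-[(triisopropylsilyl)oxy]phenyl}oxolan-3-yl}methanol
Conditions: LiAlH4, THF, 0 °C; aq. potassium sodium tartrate work-up
Reagents that add atoms: none
Why: Hydride reduction of the γ-lactone to the 1,4-diol; no stereocentre is touched, and the aryl silyl ether, the prenyl ether and the benzylic ethers should survive at 0 °C.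

**Step 11**
Reactants: 16 {(2R,3S,4S)-4-[(R)-hydroxy{3-methoxy-4-[(3-methylbut-2-en-1-yl)oxy]phenyl}methyl]-2-{3-methoxy-4-[(triisopropylsilyl)oxy]phenyl}oxolan-3-yl}methanol
Product: 18 triisopropylsilyl ether of the target with (1R,3aS,4R,6aS) configuration, via primary mesylate 17 (not isolated)
Conditions: MsCl (1.05 equiv), Et3N, CH2Cl2, −20 °C to rt
Reagents that add atoms: none
Why: Selective sulfonylation of the primary alcohol followed by intramolecular Williamson etherification (5-exo-tet) by the benzylic hydroxyl, which keeps its configuration because its C–O bond is not broken; the cis arrangement of the two arms on ring A allows closure of ring B.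

**Step 12**
Reactants: 18 triisopropylsilyl ether of the target
Product: 19 4-[(1R,3aS,4R,6aS)-4-{3-methoxy-4-[(3-methylbut-2-en-1-yl)oxy]phenyl}tetrahydro-1H,3H-furo[3,4-c]furan-1-yl]-2-methoxyphenol
Conditions: Bu4NF, AcOH, THF, 0 °C
Reagents that add atoms: none
Why: Fluoride-mediated cleavage of the aryl silyl ether under buffered conditions; the prenyl ether and the two benzylic ether centres are inert to fluoride.

**Compound list**

1 | vanillin (4-hydroxy-3-methoxybenzaldehyde) | COc1cc(C=O)ccc1O | starting material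
2 | 3-methoxy-4-[(3-methylbut-2-en-1-yl)oxy]benzaldehyde | COc1cc(C=O)ccc1OCC=C(C)C | intermediate
3 | bromomagnesium alkoxide of racemic 1-{3-methoxy-4-[(3-methylbut-2-en-1-yl)oxy]phenyl}prop-2-en-1-ol | COc1cc(C(O[Mg]Br)C=C)ccc1OCC=C(C)C | intermediate
4 | racemic 1-{3-methoxy-4-[(3-methylbut-2-en-1-yl)oxy]phenyl}prop-2-en-1-yl acetate | COc1cc(C(OC(C)=O)C=C)ccc1OCC=C(C)C | intermediate
5 | (1R)-1-{3-methoxy-4-[(3-methylbut-2-en-1-yl)oxy]phenyl}prop-2-en-1-ol | O[C@H](C=C)c1ccc(OCC=C(C)C)c(OC)c1 | intermediate
6 | (1R)-1-arylprop-2-en-1-yl 2-(tosylhydrazinylidene)acetate (aryl as in 5) | Cc1ccc(cc1)S(=O)(=O)NN=CC(=O)O[C@H](C=C)c1ccc(OCC=C(C)C)c(OC)c1 | intermediate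
7 | (1R)-1-arylprop-2-en-1-yl diazoacetate | [N-]=[N+]=CC(=O)O[C@H](C=C)c1ccc(OCC=C(C)C)c(OC)c1 | intermediate
8 | dimethyliminium chloride of the formyl diazo ester | C[N+](C)=CC(=[N+]=[N-])C(=O)O[C@H](C=C)c1ccc(OCC=C(C)C)c(OC)c1.[Cl-] | intermediate
9 | (1R)-1-arylprop-2-en-1-yl 2-diazo-3-oxopropanoate | O=CC(=[N+]=[N-])C(=O)O[C@H](C=C)c1ccc(OCC=C(C)C)c(OC)c1 | intermediate
10 | (1S,4R,5R)-4-aryl-2-oxo-3-oxabicyclo[3.1.0]hexane-1-carbaldehyde | O=C[C@]12C[C@H]1[C@H](c3ccc(OCC=C(C)C)c(OC)c3)OC2=O | intermediate
11 | zwitterion: formyl-lactone enolate carrying a CH2–DABCO ammonium arm | [O-]C=C1C(=O)O[C@@H](c2ccc(OCC=C(C)C)c(OC)c2)[C@@H]1C[N+]12CCN(CC1)CC2 | intermediate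
12 | (3R,3aS)-3-aryl-3a,4-dihydro-1H,3H-furo[3,4-c]furan-1-one | O=C1O[C@@H](c3ccc(OCC=C(C)C)c(OC)c3)[C@@H]2COC=C12 | intermediate
13 | 2-methoxy-4-(4,4,5,5-tetramethyl-1,3,2-dioxaborolan-2-yl)phenol | COc1cc(B2OC(C)(C)C(C)(C)O2)ccc1O | starting material
14 | triisopropyl[2-methoxy-4-(4,4,5,5-tetramethyl-1,3,2-dioxaborolan-2-yl)phenoxy]silane | COc1cc(B2OC(C)(C)C(C)(C)O2)ccc1O[Si](C(C)C)(C(C)C)C(C)C | intermediate
15 | (3R,3aS,6R,6aR)-3-(prenyloxyaryl)-6-(silyloxyaryl)tetrahydro-1H,3H-furo[3,4-c]furan-1-one | O=C1O[C@@H](c3ccc(OCC=C(C)C)c(OC)c3)[C@@H]2CO[C@@H](c3ccc(O[Si](C(C)C)(C(C)C)C(C)C)c(OC)c3)[C@H]12 | intermediate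
16 | (2R,3S,4S)-oxolane diol with (R)-benzylic carbinol | OC[C@H]1[C@H](c2ccc(O[Si](C(C)C)(C(C)C)C(C)C)c(OC)c2)OC[C@H]1[C@@H](O)c1ccc(OCC=C(C)C)c(OC)c1 | intermediate
17 | primary methanesulfonate of 16 | CS(=O)(=O)OC[C@H]1[C@H](c2ccc(O[Si](C(C)C)(C(C)C)C(C)C)c(OC)c2)OC[C@H]1[C@@H](O)c1ccc(OCC=C(C)C)c(OC)c1 | intermediate
18 | triisopropylsilyl ether of the target | COc1cc([C@@H]2OC[C@@H]3[C@H]2CO[C@H]3c2ccc(OCC=C(C)C)c(OC)c2)ccc1O[Si](C(C)C)(C(C)C)C(C)C | intermediate
19 | 4-[(1R,3aS,4R,6aS)-4-{3-methoxy-4-[(3-methylbut-2-en-1-yl)oxy]phenyl}tetrahydro-1H,3H-furo[3,4-c]furan-1-yl]-2-methoxyphenol | COc1cc([C@@H]2OC[C@@H]3[C@H]2CO[C@H]3c2ccc(OCC=C(C)C)c(OC)c2)ccc1O | target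

**Step count**

Total: 12 steps. Longest linear sequence: 11 steps (steps 1 to 7 and 9 to 12); step 8 is a one-step side branch.

**Steps most likely to fail**

1. Step 9. The carbometallation of the donor-deactivated, trisubstituted enol-ether double bond may be slow, so that protodeboronation of 14 wins; the rhodium enolate may also open ring A by β-oxygen elimination. The fallback sets out from 12 and uses oxocarbenium chemistry instead of a metal-catalysed 1,4-addition. Acid-catalysed addition of methanol (pyridinium p-toluenesulfonate, MeOH) gives the methyl acetal (3R,3aS,6aR)-6-methoxy-3-aryl-tetrahydro-1H,3H-furo[3,4-c]furan-1-one F1, as a mixture at the acetal carbon. Friedel–Crafts arylation of F1 with 2-methoxyphenol and BF3·OEt2 at −40 °C, through the cis-fused oxocarbenium ion and para to the hydroxyl group, should give the exo aryl lactone with a free phenol, (3R,3aS,6R,6aR)-6-(4-hydroxy-3-methoxyphenyl)-3-aryl-tetrahydro-1H,3H-furo[3,4-c]furan-1-one F2. Silylation with i-Pr3SiCl and imidazole comes back to the route at 15.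

2. Step 6. The formyl-substituted carbenoid may rearrange by hydrogen shift to a ketene, may add to the electron-rich arene, or may show poor facial selectivity. The fallback sets out from 5 and carries the aldehyde as a thioester through the carbenoid step. Steglich esterification of 5 with 3-(ethylsulfanyl)-3-oxopropanoic acid (DCC, DMAP) gives the mixed malonate (1R)-1-arylprop-2-en-1-yl 3-(ethylsulfanyl)-3-oxopropanoate F3. Regitz diazo transfer (4-acetamidobenzenesulfonyl azide, Et3N) gives the diazo compound (1R)-1-arylprop-2-en-1-yl 2-diazo-3-(ethylsulfanyl)-3-oxopropanoate F4. Rh2(OAc)4-catalysed intramolecular cyclopropanation gives S-ethyl (1R,4R,5R)-4-aryl-2-oxo-3-oxabicyclo[3.1.0]hexane-1-carbothioate F5. Fukuyama reduction (Et3SiH, Pd/C, acetone) of the thioester comes back to the route at 10.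

3. Step 7. At 100 °C the amine may deprotonate the ring-fusion CH of 12, which would lead to β-elimination of the benzylic carboxylate and aromatisation to a furan; reversible amine addition to the aldehyde may also stall the catalyst. The fallback sets out from 10 and separates ring opening from ring closure under non-basic conditions. Homoconjugate addition of iodide with MgI2 in THF at 0 °C gives the isolable iodide (4R,5R)-3-(hydroxymethylidene)-4-(iodomethyl)-5-aryl-oxolan-2-one F6. Silver-assisted intramolecular O-alkylation of the enol (Ag2O, CH2Cl2, rt) closes ring A and comes back to the route at 12.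

**Further compounds**

F1 | step 9 | (3R,3aS,6aR)-6-methoxy-3-{3-methoxy-4-[(3-methylbut-2-en-1-yl)oxy]phenyl}tetrahydro-1H,3H-furo[3,4-c]furan-1-one | O=C1O[C@@H](c3ccc(OCC=C(C)C)c(OC)c3)[C@@H]2COC(OC)[C@H]12
F2 | step 9 | (3R,3aS,6R,6aR)-6-(4-hydroxy-3-methoxyphenyl)-3-{3-methoxy-4-[(3-methylbut-2-en-1-yl)oxy]phenyl}tetrahydro-1H,3H-furo[3,4-c]furan-1-one | O=C1O[C@@H](c3ccc(OCC=C(C)C)c(OC)c3)[C@@H]2CO[C@@H](c3ccc(O)c(OC)c3)[C@H]12
F3 | step 6 | (1R)-1-{3-methoxy-4-[(3-methylbut-2-en-1-yl)oxy]phenyl}prop-2-en-1-yl 3-(ethylsulfanyl)-3-oxopropanoate | CCSC(=O)CC(=O)O[C@H](C=C)c1ccc(OCC=C(C)C)c(OC)c1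
F4 | step 6 | (1R)-1-{3-methoxy-4-[(3-methylbut-2-en-1-yl)oxy]phenyl}prop-2-en-1-yl 2-diazo-3-(ethylsulfanyl)-3-oxopropanoate | CCSC(=O)C(=[N+]=[N-])C(=O)O[C@H](C=C)c1ccc(OCC=C(C)C)c(OC)c1
F5 | step 6 | S-ethyl (1R,4R,5R)-4-{3-methoxy-4-[(3-methylbut-2-en-1-yl)oxy]phenyl}-2-oxo-3-oxabicyclo[3.1.0]hexane-1-carbothioate | CCSC(=O)[C@]12C[C@H]1[C@H](c3ccc(OCC=C(C)C)c(OC)c3)OC2=O
F6 | step 7 | (4R,5R)-3-(hydroxymethylidene)-4-(iodomethyl)-5-{3-methoxy-4-[(3-methylbut-2-en-1-yl)oxy]phenyl}oxolan-2-one | OC=C1C(=O)O[C@@H](c2ccc(OCC=C(C)C)c(OC)c2)[C@@H]1CI
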